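At late times the red run went nearly flat, reading 69.7% at 15.0 min and 71.8% at 20.0 min.

| setting | red | violet | Friday's | Sunday's |
|---|---|---|---|---|
| solid substrate | 0.50 M | 2 M | 1.0 M | 1.0 M |
| temperature | 65 °C | 78 °C | 85 °C | 70 °C |
| remark | run made earlier | run made earlier |  |  |
| time |  |  | 10 min | 10 min |

| run | time / min | target / % |
|---|---|---|
| red | 4.00 | 37.9 |
| red | 6.00 | 51.0 |
| red | 10.0 | 63.6 |
| red | 15.0 | 69.7 |
| red | 20.0 | 71.8 |
| violet | 0.500 | 0.8 |
| violet | 1.50 | 4.0 |
| violet | 3.00 | 11.5 |
| violet | 4.00 | 17.1 |
| violet | 6.00 | 29.9 |
| violet | 8.00 | 44.1 |

(readings scatter by 0.5 percentage points)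

- what was read earlier has a scatter of 0.5 percentage points, one standard deviation
- at the start none of the solid substrate is in solution
- what has only dissolved of solid substrate counts as not reacted
- a reading or a percentage of target counts all its forms, free or not

* the best flask by amount of target, in percent of the solid substrate charged; "all alike" if 1.5 percentage points covers them all (Friday's / Sunday's / all alike)
* amount of target at the end, in percent of the solid substrate charged, Friday's
* amount of target at the end, in percent of the solid substrate charged, Sunday's

I wrote the balance of the solid substrate: what was charged is what still lies solid plus what has dissolved. In the violet run, target rose almost steadily towards the end, so I read a supply rate r from its last two readings, supposing that neither the temperature nor the size of the charge matters much to dissolving while solid lies in the flask: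

r = 0.142 M/min

emptying time = [solid substrate] charged / r = 7.04 min

This emptying time is shorter than the 10 min both flasks run, so I committed to the solid being gone from both before the end, and to Friday's, the hotter flask, leading.

The weak link was r, since target is one part of what dissolved. Taking the red run's last reading as a rough share of target in what dissolved, I divided r by it and got 0.198 M/min, hence an emptying time of 5.06 min, so I held a window, not a value.

The forecast said Friday's, with 68% for Friday's and 48% for Sunday's, reading the violet run thus: “This looks like dissolution into a saturated solution”.

The flasks gave 89.4% for Friday's and 68.3% for Sunday's, so Friday's led.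

    starting material ⇌ target (K = 0.780, k = 0.490 /min, Ea = 87.0 kJ/mol, ΔH = −8.00 kJ/mol)
    starting material ⇌ isomer of the product (K = 2.70, k = 0.160 /min, Ea = 90.0 kJ/mol, ΔH = −63.0 kJ/mol)
    starting material ⇌ third isomer (K = 0.510, k = 0.490 /min, Ea = 88.0 kJ/mol, ΔH = 29.0 kJ/mol)
    crystals ⇌ target, rate k4*(cs4 - [target]) while solid is left; crystals form when [target] > cs4 (solubility = 12.0 mM, k = 13.0 /min)
    starting material + target ⇌ idle adduct, settled at all times (K = 0.460 /M, ΔH = −38.0 kJ/mol)
    solid substrate ⇌ starting material, rate k6*(cs6 - [starting material]) while solid is left; crystals form when [starting material] > cs6 (solubility = 0.820 M, k = 0.250 /min)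
    (constants at 70 °C)

Sunday's flask held 18.4% of its charge as solid substrate at 5.00 min and 0% at 10.0 min, so it emptied between those times, where the window of 5.06 min to 7.04 min also lies. The neighbour of Sunday's charged with 1.7 M has the window 8.59 min to 12.0 min, which straddles its 10.0 min. At that time this neighbour still held 9.67% of its charge as solid substrate, and its target stood at 52.6%.

The runs stem from a simulated flask from invented constants; the scatter is artificial.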